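**Assumption:** the target SMILES corresponds to (R) at the carbinol carbon by CIP (O > aryl > CH2 > H). Ring B is a 2,6-dihydroxy-4-alkylphenyl ether, and ring A is a 3-hydroxy-5-alkylphenyl ether.

**Retrosynthesis**
- Last step: demethylate the three aryl methyl ethers of the permethylated macrocycle. Before that, hydrogenate the ring-closing alkene.
- The 22-membered ring (meta/para diaryl ether cyclophane) is closed by ring-closing metathesis (RCM) of a terminal diene. The homoallylic carbinol is set beforehand by Brown asymmetric allylation of an aryl aldehyde.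
- The diene comes from B-alkyl Suzuki coupling of a 9-BBN-alkylborane (from 1,11-dodecadiene) onto an aryl bromide.
- The aryl bromide comes from Ullmann diaryl-ether coupling of syringaldehyde with 3,5-dibromoanisole. Syringaldehyde supplies ring B already carrying the 2,6-dioxygenation and the aldehyde.

**Step 1**
Reactants: 1 syringaldehyde (4-hydroxy-3,5-dimethoxybenzaldehyde); 2 3,5-dibromoanisole (3 equiv)
Product: 3 4-(3-bromo-5-methoxyphenoxy)-3,5-dimethoxybenzaldehyde
Conditions: CuI (10 mol%), picolinic acid (20 mol%), K3PO4, DMSO, 90–110 °C
Reagents that add atoms: none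
Why: Cu/picolinic acid Ullmann-type C–O coupling tolerates hindered 2,6-disubstituted phenols and aldehydes. Excess dibromide suppresses double arylation. No stereocenter is involved.

**Step 2**
Reactants: 4 1,11-dodecadiene (3 equiv relative to 5); 5 9-BBN
Product: 6 B-(dodec-11-en-1-yl)-9-BBN
Conditions: THF, rt, 3 h (solution used directly in Step 3)
Reagents that add atoms: none (both reactants are incorporated in 6)
Why: Hydroboration of a terminal alkene by 9-BBN is selective for the terminal carbon. Excess diene consumes all B–H, so the aldehyde in Step 3 is not reduced.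

**Step 3**
Reactants: 3 aryl bromide; 6 alkylborane (1.5 equiv)
Product: 7 4-[3-(dodec-11-en-1-yl)-5-methoxyphenoxy]-3,5-dimethoxybenzaldehyde
Conditions: Pd(dppf)Cl2 (5 mol%), 3 M aq. K3PO4, THF, 65 °C
Reagents that add atoms: none beyond reactant 6
Why: B-alkyl Suzuki–Miyaura coupling of an sp3 borane with an aryl bromide. The aldehyde, the diaryl ether and the terminal alkene are untouched.

**Step 4**
Reactants: 7 aldehyde; 8 (+)-B-allyldiisopinocampheylborane, prepared from (−)-α-pinene (1.5 equiv)
Product: 9 (R)-1-{4-[3-(dodec-11-en-1-yl)-5-methoxyphenoxy]-3,5-dimethoxyphenyl}but-3-en-1-ol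
Conditions: 8, Et2O, −78 °C, 2 h; then MeOH, 3 M NaOH, 30% H2O2, 0 °C to rt
Reagents that add atoms: 8, SMILES C=CCB(C1CC2CC(C1C)C2(C)C)C1CC2CC(C1C)C2(C)C (pinane stereo from (−)-α-pinene; it adds the allyl group)
Why: Brown asymmetric allylboration goes through a chair Zimmerman–Traxler transition state with the aryl group equatorial. The reagent from (−)-α-pinene delivers allyl to the Re face, giving the (R)-carbinol. This is the only stereocenter-forming step, and I expect about 90% ee or better. Confirm the sense by Mosher ester analysis.

**Step 5**
Reactants: 9 diene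
Product: 10 macrocyclic alkene (E/Z mixture), 22-membered ring
Conditions: Hoveyda–Grubbs II (10 mol%), 1,4-benzoquinone (10 mol%), toluene, 2 mM, 60 °C, open to N2 (ethylene released)
Reagents that add atoms: none
Why: Ring-closing olefin metathesis at high dilution. The free homoallylic OH and the aryl ethers are tolerated. Benzoquinone suppresses Ru–H alkene isomerisation. The double-bond geometry is irrelevant because it is hydrogenated next, and the stereocenter is not touched.

**Step 6**
Reactants: 10 macrocyclic alkene
Product: 11 permethylated saturated macrocycle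
Conditions: H2 (1 atm), 10% Pd/C, EtOAc, rt, 2 h
Reagents that add atoms: none (only H added)
Why: Heterogeneous hydrogenation of the disubstituted C=C. Neutral solvent and a short reaction time avoid benzylic C–OH hydrogenolysis, and the aryl methyl ethers are stable.

**Step 7**
Reactants: 11 permethylated macrocycle
Product: 12 gravicycle
Conditions: BBr3 (6 equiv), CH2Cl2, −78 °C to 0 °C, 3 h; quench with MeOH/H2O at 0 °C
Reagents that add atoms: none (gives OH in place of OMe)
Why: BBr3 cleaves the three aryl methyl ethers, leaving the diaryl ether and the secondary alcohol. The low temperature minimises benzylic ionisation, so the carbinol configuration is retained.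

**Compound list**
1 | syringaldehyde | COc1cc(C=O)cc(OC)c1O | starting material
2 | 3,5-dibromoanisole | COc1cc(Br)cc(Br)c1 | starting material
3 | 4-(3-bromo-5-methoxyphenoxy)-3,5-dimethoxybenzaldehyde | COc1cc(Br)cc(Oc2c(OC)cc(C=O)cc2OC)c1 | intermediate
4 | 1,11-dodecadiene | C=CCCCCCCCCC=C | starting material
5 | 9-BBN (9-borabicyclo[3.3.1]nonane) | [BH]1C2CCCC1CCC2 | starting material
6 | B-(dodec-11-en-1-yl)-9-BBN | C=CCCCCCCCCCCB1C2CCCC1CCC2 | intermediate (in situ)
7 | 4-[3-(dodec-11-en-1-yl)-5-methoxyphenoxy]-3,5-dimethoxybenzaldehyde | COc1cc(CCCCCCCCCCC=C)cc(Oc2c(OC)cc(C=O)cc2OC)c1 | intermediate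
8 | (+)-B-allyldiisopinocampheylborane (from (−)-α-pinene) | C=CCB(C1CC2CC(C1C)C2(C)C)C1CC2CC(C1C)C2(C)C (pinane stereo not encoded) | reagent (starting material)
9 | (R)-homoallylic alcohol | COc1cc(CCCCCCCCCCC=C)cc(Oc2c(OC)cc(cc2OC)[C@H](O)CC=C)c1 | intermediate
10 | macrocyclic alkene (E/Z) | COc1cc2cc(c1)Oc1c(OC)cc(cc1OC)[C@H](O)CC=CCCCCCCCCCC2 | intermediate
11 | permethylated saturated macrocycle | COc1cc2cc(c1)Oc1c(OC)cc(cc1OC)[C@H](O)CCCCCCCCCCCCC2 | intermediate
12 | gravicycle | Oc1cc2cc(c1)Oc1c(O)cc(cc1O)[C@H](O)CCCCCCCCCCCCC2 | target

**Totals:** 7 steps (Step 2 is a reagent preparation used directly in Step 3). Longest linear sequence: 6 steps (1 → 3 → 4 → 5 → 6 → 7 from syringaldehyde).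

**Three steps most likely to fail**
1. **Step 1 (Ullmann).** The hindered, electron-poor syringaldehyde phenoxide is coupled with an electron-rich aryl bromide, so conversion may be low. Fallback: SNAr of 3-bromo-5-methoxyphenol onto 4-fluoro-3,5-dimethoxybenzaldehyde, or Cu-catalysed arylation of 1 with a diaryliodonium salt.
2. **Step 5 (macro-RCM).** Oligomerisation or alkene isomerisation could compete with ring closure. Fallback: close the ring by intramolecular B-alkyl Suzuki coupling of the aryl bromide with an alkylborane made in situ from a terminal alkene on the ring-B side chain, which needs no hydrogenation. Ring-closing alkyne metathesis of a diyne followed by alkyne hydrogenation is another option.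
3. **Step 7 (BBr3).** The benzylic alcohol could ionise and racemise or brominate. Fallback: acetylate the carbinol first, demethylate (BBr3 or NaSEt/DMF), then remove the acetate with K2CO3/MeOH.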